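**Retrosynthetic overview**

- The α-methylene ketone comes from oxidation of an allylic alcohol. That alcohol comes from a Nozaki–Hiyama–Kishi union of a 2-iodoallyl butenolide with the aryloxyacetaldehyde made from 7-hydroxy-8-methoxycoumarin.
- The alkenyl iodide is unmasked from a 2-silylallyl group by ipso-iododesilylation, because silicon, unlike iodine, is inert to low-valent nickel.
- The furan-2(5H)-one is closed by an enantioconvergent reductive (3+2) annulation: a racemic 1-chloroalkyl phenyl carbonate supplies the C5–O1–C2(=O) triad and propyne supplies C4H=C3(CH3), forming C5–C4 and C2–C3.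
- The enabling feature is that the sp3 carbon C5 of the furanone is joined through the ring oxygen O1 to the carbonyl C2. This C–O–C(=O) triad can be lifted out intact, with C5 as an easily activated α-oxy C–Cl centre and C2 as an acyl acceptor carrying a phenoxide leaving group.
- Ring order: the coumarin bicycle is bought intact; the furanone is the only ring made (step 6). The carbonate comes from an aldehyde and phenyl chloroformate, the aldehyde from but-3-yn-1-ol.

Key step: step 6

Remark: the target descriptor corresponds to (R) at C5 of the furanone; 7-hydroxy-8-methoxycoumarin is taken as purchasable; the ligand antipode in step 6 that gives the (R)-lactone must be fixed in first runs, and the route is written for that antipode.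

**Route**

Step 1
Reactants: 1 7-hydroxy-8-methoxy-2H-chromen-2-one; 2 2-bromo-1,1-diethoxyethane
Product: 3 7-(2,2-diethoxyethoxy)-8-methoxy-2H-chromen-2-one
Conditions: K2CO3, KI (cat.), DMF, 110 °C
Reagents that add atoms: none
Why: Williamson ether synthesis; the phenoxide of the only acidic site displaces the primary bromide, and the coumarin lactone tolerates carbonate base in DMF.

Step 2
Reactants: 3 7-(2,2-diethoxyethoxy)-8-methoxy-2H-chromen-2-one
Product: 4 2-[(8-methoxy-2-oxo-2H-chromen-7-yl)oxy]acetaldehyde
Conditions: 2 M aq. HCl, THF, 50 °C; dried by azeotrope before use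
Reagents that add atoms: water, O
Why: Acid-catalysed acetal hydrolysis; dilute aqueous acid at moderate temperature should avoid the cyclodehydration onto C6 that needs strong dehydrating acid.

Step 3
Reactants: 5 but-3-yn-1-ol
Product: 6 3-(triethylsilyl)but-3-en-1-ol
Conditions: Et3SiH (1.2 equiv), [Cp*Ru(MeCN)3]PF6 (1 mol %), CH2Cl2, 0 °C → rt
Reagents that add atoms: triethylsilane, CC[SiH](CC)CC
Why: Ruthenium-catalysed Markovnikov hydrosilylation of a terminal alkyne places silicon on the internal carbon and tolerates the free hydroxyl group.

Step 4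
Reactants: 6 3-(triethylsilyl)but-3-en-1-ol
Product: 7 3-(triethylsilyl)but-3-enal
Conditions: Dess–Martin periodinane, NaHCO3, CH2Cl2, 0 °C; crude aldehyde used at once
Reagents that add atoms: none
Why: Dess–Martin oxidation under buffered, non-basic conditions should give the β,γ-unsaturated aldehyde without moving the double bond into conjugation.

Step 5
Reactants: 7 3-(triethylsilyl)but-3-enal
Product: 8 rac-1-chloro-3-(triethylsilyl)but-3-en-1-yl phenyl carbonate
Conditions: PhOCOCl (1.1 equiv), pyridine (5 mol %), CH2Cl2, −20 → 0 °C; filtration through a short neutral pad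
Reagents that add atoms: phenyl chloroformate, O=C(Cl)Oc1ccccc1
Why: Pyridine-catalysed addition of an aldehyde carbonyl across the C–Cl bond of a chloroformate (1-chloroalkyl carbonate synthesis); the new centre forms racemic, which step 6 is designed to accept.

Step 6
Reactants: 8 rac-1-chloro-3-(triethylsilyl)but-3-en-1-yl phenyl carbonate; 9 propyne
Product: 10 (5R)-3-methyl-5-[2-(triethylsilyl)prop-2-en-1-yl]furan-2(5H)-one
Conditions: NiBr2·glyme (10 mol %), chiral 4,4'-dialkyl-2,2'-bi(2-oxazoline) (12 mol %), Mn powder (2 equiv), propyne (5 equiv, THF solution), DMA, 0 °C, sealed vessel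
Reagents that add atoms: none
Why: Proposed new method: a chiral bi(oxazoline)–Ni(I) species should abstract chlorine from either enantiomer of 8 to give one planar α-carbonatoalkyl radical, which nickel recaptures as a C,O-chelated alkylnickel whose diastereomers interconvert by reversible Ni–C homolysis; syn-carbonickelation of propyne (alkyl to the CH terminus, nickel to the methyl-bearing carbon) then forms C5–C4, the cis-alkenylnickel adds to the carbonate carbonyl to form C3–C2, β-aryloxide elimination releases the lactone, and Mn returns Ni(II) to Ni(0). The closest known reaction types are the transition-metal-catalysed (3+2) annulations of ortho-acyl or ortho-ester aryl halides and arylboron reagents with alkynes (indenols, indenones), the nickel-catalysed enantioconvergent couplings of racemic 1-haloalkyl esters, and the acyl substitution of alkenylnickel species on esters. The one ring formed, the furan-2(5H)-one, closes by 5-exo-trig attack of the alkenyl carbon on the carbonate C=O, and only the cis arrangement of the two new bonds on the former alkyne can close. The C5 stereocentre is set under catalyst control in the C(sp3)–C(sp2) bond-forming insertion, so racemic 8 should converge on the (R)-lactone; because α-acyloxyalkyl radicals add only slowly to unactivated alkynes, capture by nickel should outrun the uncatalysed racemic addition. The step needs regioselectivity (methyl next to the carbonyl), secured by the preference of the nickel-bound alkyl (and of any free radical) for the unhindered alkyne CH. It also needs chemoselectivity for C–Cl over the carbonate and the vinylsilane, secured by the easy activation of the α-oxy C–Cl bond and by using a phenyl carbonate, which neither adds to Ni(0) at 0 °C nor can shed its aryl group in an O-cyclisation.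

Step 7
Reactants: 10 (5R)-3-methyl-5-[2-(triethylsilyl)prop-2-en-1-yl]furan-2(5H)-one
Product: 11 (5R)-5-(2-iodoprop-2-en-1-yl)-3-methylfuran-2(5H)-one
Conditions: NIS (1.3 equiv), (CF3)2CHOH, 0 °C, dark
Reagents that add atoms: N-iodosuccinimide, O=C1CCC(=O)N1I
Why: Electrophilic ipso-iododesilylation of a vinylsilane puts iodine where silicon was; the electron-poor butenolide alkene should not react with NIS and the non-basic medium leaves C5 untouched.

Step 8
Reactants: 11 (5R)-5-(2-iodoprop-2-en-1-yl)-3-methylfuran-2(5H)-one; 4 2-[(8-methoxy-2-oxo-2H-chromen-7-yl)oxy]acetaldehyde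
Product: 12 7-({2-hydroxy-3-[((2R)-4-methyl-5-oxo-2,5-dihydrofuran-2-yl)methyl]but-3-en-1-yl}oxy)-8-methoxy-2H-chromen-2-one (both carbinol epimers)
Conditions: CrCl2 (4 equiv), NiCl2 (2 mol %), DMF, rt; 4 (1.5 equiv); aqueous work-up
Reagents that add atoms: none
Why: Nozaki–Hiyama–Kishi coupling; the organochromium species adds only to the aldehyde and is too weakly basic to touch the lactone, the coumarin or the C5–H, and the uncontrolled carbinol centre is removed in step 9.

Step 9
Reactants: 12 7-({2-hydroxy-3-[((2R)-4-methyl-5-oxo-2,5-dihydrofuran-2-yl)methyl]but-3-en-1-yl}oxy)-8-methoxy-2H-chromen-2-one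
Product: 13 8-methoxy-7-({3-[((2R)-4-methyl-5-oxo-2,5-dihydrofuran-2-yl)methyl]-2-oxobut-3-en-1-yl}oxy)-2H-chromen-2-one
Conditions: Dess–Martin periodinane, NaHCO3, CH2Cl2, 0 °C → rt; product kept cold
Reagents that add atoms: none
Why: Dess–Martin oxidation of the allylic alcohol to the α-methylene ketone; no base able to epimerise C5 or to add to the new enone is present.

**Compound list**

1 | 7-hydroxy-8-methoxy-2H-chromen-2-one | COc1c(O)ccc2ccc(=O)oc12 | starting material
2 | 2-bromo-1,1-diethoxyethane | CCOC(CBr)OCC | starting material
3 | 7-(2,2-diethoxyethoxy)-8-methoxy-2H-chromen-2-one | CCOC(COc1ccc2ccc(=O)oc2c1OC)OCC | intermediate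
4 | 2-[(8-methoxy-2-oxo-2H-chromen-7-yl)oxy]acetaldehyde | O=CCOc1ccc2ccc(=O)oc2c1OC | intermediate
5 | but-3-yn-1-ol | C#CCCO | starting material
6 | 3-(triethylsilyl)but-3-en-1-ol | C=C(CCO)[Si](CC)(CC)CC | intermediate
7 | 3-(triethylsilyl)but-3-enal | C=C(CC=O)[Si](CC)(CC)CC | intermediate
8 | rac-1-chloro-3-(triethylsilyl)but-3-en-1-yl phenyl carbonate | C=C(CC(Cl)OC(=O)Oc1ccccc1)[Si](CC)(CC)CC | intermediate
9 | propyne | CC#C | starting material
10 | (5R)-3-methyl-5-[2-(triethylsilyl)prop-2-en-1-yl]furan-2(5H)-one | C=C(C[C@@H]1C=C(C)C(=O)O1)[Si](CC)(CC)CC | intermediate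
11 | (5R)-5-(2-iodoprop-2-en-1-yl)-3-methylfuran-2(5H)-one | C=C(I)C[C@@H]1C=C(C)C(=O)O1 | intermediate
12 | 7-({2-hydroxy-3-[((2R)-4-methyl-5-oxo-2,5-dihydrofuran-2-yl)methyl]but-3-en-1-yl}oxy)-8-methoxy-2H-chromen-2-one (both carbinol epimers) | C=C(C[C@@H]1C=C(C)C(=O)O1)C(O)COc1ccc2ccc(=O)oc2c1OC | intermediate
13 | 8-methoxy-7-({3-[((2R)-4-methyl-5-oxo-2,5-dihydrofuran-2-yl)methyl]-2-oxobut-3-en-1-yl}oxy)-2H-chromen-2-one | C=C(C[C@@H]1C=C(C)C(=O)O1)C(=O)COc1ccc2ccc(=O)oc2c1OC | target

**Count and risks**

Total step count: 9. Longest linear sequence: 7 steps (5 → 6 → 7 → 8 → 10 → 11 → 12 → 13; steps 1 and 2 form the side branch that enters at step 8).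

Steps most likely to fail:

1. Step 6 (Proposed new method). The free α-carbonatoalkyl radical may add to propyne, or be reduced, before nickel captures it, which would erode the enantiomeric purity. β-Hydride elimination from the alkylnickel toward a diene, and nickel-induced oligomerisation of propyne, may also consume substrate and catalyst. Fallback with known chemistry, setting out from 7 and 9 and coming back at 10: catalytic asymmetric addition of propyne 9 to aldehyde 7 (dimethylzinc, ProPhenol-type ligand) should give (4R)-2-(triethylsilyl)hept-1-en-5-yn-4-ol F1. Hydroxyl-directed trans-hydroalumination and iodination (Red-Al, then I2) should give (4R,5Z)-6-iodo-2-(triethylsilyl)hepta-1,5-dien-4-ol F2. Palladium-catalysed carbonylative lactonisation (PdCl2(PPh3)2, CO, Et3N, THF) should then close the furanone to 10, the lactone carbonyl coming from CO.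

2. Step 5. The amine catalyst may move the β,γ double bond of 7 into conjugation before the carbonyl group is trapped, and the α-chloroalkyl carbonate may hydrolyse during isolation. Fallback, setting out from 7 and coming back at 10: catalytic asymmetric addition of divinylzinc (chiral amino alcohol catalyst) should give (3R)-5-(triethylsilyl)hexa-1,5-dien-3-ol F3. Acylation with methacryloyl chloride (Et3N, DMAP) should give (3R)-5-(triethylsilyl)hexa-1,5-dien-3-yl 2-methylprop-2-enoate F4. Ring-closing metathesis with a second-generation ruthenium benzylidene catalyst should join the vinyl and methacrylate alkenes to give 10; the hindered 1-silylvinyl group should stay out of the metathesis.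

3. Step 8. Aldehyde 4 tends to hydrate and oligomerise, so the organochromium species may be protonated before it meets a free carbonyl group, and oxidative addition of the hindered 2-iodoalkene may be slow. Fallback, setting out from 4 and 11 and coming back at 13 (step 9 is then not needed): Pinnick oxidation of 4 should give [(8-methoxy-2-oxo-2H-chromen-7-yl)oxy]acetic acid F5, and oxalyl chloride with catalytic DMF should give [(8-methoxy-2-oxo-2H-chromen-7-yl)oxy]acetyl chloride F6. Iodide 11 with hexamethylditin and Pd(PPh3)4 should give (5R)-3-methyl-5-[2-(trimethylstannyl)prop-2-en-1-yl]furan-2(5H)-one F7. Stille acylation of F7 with F6 under neutral palladium catalysis should give the enone 13 directly.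

**Further compounds**

F1 | step 6 | (4R)-2-(triethylsilyl)hept-1-en-5-yn-4-ol | C=C(C[C@@H](O)C#CC)[Si](CC)(CC)CC
F2 | step 6 | (4R,5Z)-6-iodo-2-(triethylsilyl)hepta-1,5-dien-4-ol | C=C(C[C@@H](O)/C=C(/C)I)[Si](CC)(CC)CC
F3 | step 5 | (3R)-5-(triethylsilyl)hexa-1,5-dien-3-ol | C=C(C[C@@H](O)C=C)[Si](CC)(CC)CC
F4 | step 5 | (3R)-5-(triethylsilyl)hexa-1,5-dien-3-yl 2-methylprop-2-enoate | C=C(C[C@@H](OC(=O)C(C)=C)C=C)[Si](CC)(CC)CC
F5 | step 8 | [(8-methoxy-2-oxo-2H-chromen-7-yl)oxy]acetic acid | OC(=O)COc1ccc2ccc(=O)oc2c1OC
F6 | step 8 | [(8-methoxy-2-oxo-2H-chromen-7-yl)oxy]acetyl chloride | ClC(=O)COc1ccc2ccc(=O)oc2c1OC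
F7 | step 8 | (5R)-3-methyl-5-[2-(trimethylstannyl)prop-2-en-1-yl]furan-2(5H)-one | C=C(C[C@@H]1C=C(C)C(=O)O1)[Sn](C)(C)C
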